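**Retrosynthetic overview** (ring A = trione ring, C1–C6 with C6 the spiro carbon, C2 the acetyl-bearing carbon, C4 the diprenyl carbon; rings B/C = hydrindane, primed 1H-indene locants, C6' = C6)
1. Target 23 ⇐ desilylation and gem-diprenylation at C4 of spiro trione 19.
2. Ring A: 19 ⇐ β-keto ester 15 + diketene: C3–C4 by C-acetoacetylation of the C4 enolate, C1–C2 by Dieckmann closure. Enabling feature: the quaternary spiro carbon C6 carries an axial ester (C1) and an equatorial acetyl group (C5, C4), so only C4 can enolise and C1 is the one acyl acceptor 1,5 to C2.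
3. 15 ⇐ ester 12 by equatorial acetylation (sets spiro C6); 12 ⇐ hydrindene 9 by Markovnikov hydration of C4'=C5'.
4. Rings B and C together: 9 ⇐ triene 8 by intramolecular Diels–Alder (C3a'–C7a' and C6'–C7'); 8 ⇐ (R)-linalool (C1' from the chiral pool) by allylic oxidation and olefination.
5. Order of ring formation: B + C (step 5), then A (step 9).

Key step: step 9

Remark: the β-triketones are drawn as the enol tautomer of the given SMILES although they will exist as tautomer mixtures, and (R)-(−)-linalool of high enantiomeric purity is taken as the commercial starting material.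

**Step 1**
Reactants: 1 (R)-(−)-linalool; 2 triethylsilyl trifluoromethanesulfonate
Product: 3 (3R)-3,7-dimethyl-3-[(triethylsilyl)oxy]octa-1,6-diene
Conditions: TESOTf, 2,6-lutidine, CH2Cl2, −78 to 0 °C
Reagents that add atoms: triethylsilyl trifluoromethanesulfonate (2), CC[Si](CC)(CC)OS(=O)(=O)C(F)(F)F
Why: Silylation of the tertiary allylic alcohol with a silyl triflate and a hindered pyridine base leaves the stereocentre (later C1') untouched and blocks oxa-conjugate addition and elimination in steps 4 and 5.

**Step 2**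
Reactants: 3 (3R)-3,7-dimethyl-3-[(triethylsilyl)oxy]octa-1,6-diene; 4 tert-butyl hydroperoxide
Product: 5 (2E,6R)-2,6-dimethyl-6-[(triethylsilyl)oxy]octa-2,7-dien-1-ol
Conditions: SeO2 (cat.), t-BuOOH, salicylic acid (cat.), CH2Cl2, rt
Reagents that add atoms: tert-butyl hydroperoxide (4, terminal oxygen source relayed through SeO2), CC(C)(C)OO
Why: Catalytic SeO2 allylic oxidation (ene reaction then [2,3]-shift) should hydroxylate the (E)-methyl group of the trisubstituted alkene selectively, while the vinyl group on the quaternary carbon has no allylic hydrogen and cannot react.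

**Step 3**
Reactants: 5 (2E,6R)-2,6-dimethyl-6-[(triethylsilyl)oxy]octa-2,7-dien-1-ol
Product: 6 (2E,6R)-2,6-dimethyl-6-[(triethylsilyl)oxy]octa-2,7-dienal
Conditions: PhI(OAc)2, TEMPO (cat.), CH2Cl2, rt
Reagents that add atoms: none
Why: Oxoammonium (TEMPO/PhI(OAc)2) oxidation of a primary allylic alcohol to the enal is mild, should not isomerise the (E)-alkene and tolerates the silyl ether.

**Step 4**
Reactants: 6 (2E,6R)-2,6-dimethyl-6-[(triethylsilyl)oxy]octa-2,7-dienal; 7 trimethyl phosphonoacetate
Product: 8 methyl (2E,4E,8R)-4,8-dimethyl-8-[(triethylsilyl)oxy]deca-2,4,9-trienoate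
Conditions: NaH, THF, 0 °C to rt
Reagents that add atoms: trimethyl phosphonoacetate (7), COC(=O)CP(=O)(OC)OC
Why: Horner–Wadsworth–Emmons olefination of the α-branched enal with the stabilised phosphonate anion should give the (2E,4E)-dienoate, the new C2=C3 bond being E under the usual thermodynamic control.

**Step 5**
Reactants: 8 methyl (2E,4E,8R)-4,8-dimethyl-8-[(triethylsilyl)oxy]deca-2,4,9-trienoate
Product: 9 methyl (1R,3aR,6S,7aS)-1,4-dimethyl-1-[(triethylsilyl)oxy]-2,3,3a,6,7,7a-hexahydro-1H-indene-6-carboxylate
Conditions: toluene (0.01 M), BHT (cat.), 190 °C, sealed tube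
Reagents that add atoms: none
Why: Thermal intramolecular Diels–Alder reaction of a 1,3,8-nonatriene (ester-activated diene, terminal alkene as dienophile) closes rings B and C at once: suprafacial addition through the exo-tether (anti) transition state, preferred because the syn alternative would force the fully substituted carbinol carbon under the 2-methyl-substituted diene, should give the trans ring fusion; the silyloxy group takes the inside position and the methyl group the anti position on the allylic carbon of the dienophile (inside-alkoxy arrangement), so that C7a' forms with OSiEt3 cis to C7'; and the (E)-ester ends up cis to the C3a'–C3' bond, that is pseudo-axial on the face of H-7a'.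

**Step 6**
Reactants: 9 methyl (1R,3aR,6S,7aS)-1,4-dimethyl-1-[(triethylsilyl)oxy]-2,3,3a,6,7,7a-hexahydro-1H-indene-6-carboxylate; 10 dioxygen
Product: 11 methyl (1R,3aR,4R,6S,7aS)-4-hydroxy-1,4-dimethyl-1-[(triethylsilyl)oxy]octahydro-1H-indene-6-carboxylate
Conditions: Co(acac)2 (cat.), PhSiH3, O2 (1 atm), THF, rt
Reagents that add atoms: dioxygen (10), O=O
Why: Mukaiyama hydration: hydrogen-atom transfer from a cobalt hydride to C5' gives the tertiary C4' radical (Markovnikov), whose capture by O2 should occur from the equatorial direction because the axial side is screened by the pseudo-axial ester at C6' and by H-7a', placing the hydroxyl equatorial and the methyl group axial, cis to the ester.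

**Step 7**
Reactants: 11 methyl (1R,3aR,4R,6S,7aS)-4-hydroxy-1,4-dimethyl-1-[(triethylsilyl)oxy]octahydro-1H-indene-6-carboxylate; 2 triethylsilyl trifluoromethanesulfonate
Product: 12 methyl (1R,3aR,4R,6S,7aS)-1,4-dimethyl-1,4-bis[(triethylsilyl)oxy]octahydro-1H-indene-6-carboxylate
Conditions: TESOTf, 2,6-lutidine, CH2Cl2, 0 °C
Reagents that add atoms: triethylsilyl trifluoromethanesulfonate (2), CC[Si](CC)(CC)OS(=O)(=O)C(F)(F)F
Why: Silyl triflate silylation of the equatorial tertiary alcohol is needed because a free hydroxyl would be acylated in steps 8 and 9; no stereocentre is touched.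

**Step 8**
Reactants: 12 methyl (1R,3aR,4R,6S,7aS)-1,4-dimethyl-1,4-bis[(triethylsilyl)oxy]octahydro-1H-indene-6-carboxylate; 13 acetyl chloride
Product: 15 methyl (1R,3aR,4R,6S,7aS)-6-acetyl-1,4-dimethyl-1,4-bis[(triethylsilyl)oxy]octahydro-1H-indene-6-carboxylate, via lithium ester enolate 14 (not isolated)
Conditions: LiN(i-Pr)2, THF, −78 °C; then enolate added to AcCl, THF, −78 °C
Reagents that add atoms: acetyl chloride (13), CC(=O)Cl
Why: C-Acylation of a lithium ester enolate with an acid chloride (crossed Claisen-type acylation) creates the quaternary spiro carbon: the exocyclic enolate should be attacked from the equatorial direction because the axial side is blocked by the syn-axial 4'-methyl group and H-7a', so the acetyl group becomes equatorial and the ester axial (cis to the 4'-methyl group), which is the configuration of C6 in the target.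

**Step 9**
Reactants: 15 methyl (1R,3aR,4R,6S,7aS)-6-acetyl-1,4-dimethyl-1,4-bis[(triethylsilyl)oxy]octahydro-1H-indene-6-carboxylate; 16 diketene
Product: 19 bis(triethylsilyl) ether of the unprenylated spiro trione, via lithium enolate 17 (not isolated), via triketo ester 18 (not isolated)
Conditions: LiN(SiMe3)2 (1.1 equiv), THF, −78 °C; diketene, −78 to 0 °C; then LiN(SiMe3)2 (2 equiv), 0 to 40 °C; aq. NH4Cl
Reagents that add atoms: diketene (16), C=C1CC(=O)O1
Why: Proposed new method: the kinetic lithium enolate 17 (C4 is the only enolisable carbon because the spiro carbon C6 is quaternary) should attack the strained acyl carbon of diketene, the β-lactone opening to the enolate of 1,3,5-triketone 18 (C3–C4 bond); after proton transfer the C2 carbanion, stabilised between C3=O and the acetyl C=O, sits 1,5 to the ester carbon C1 and should close ring A by a 6-exo-trig Dieckmann (Claisen) condensation with loss of methoxide (C1–C2 bond), the product being trapped as the β-triketone anion. The closest known reaction types are the C-acetoacetylation of carbanions and stabilised enolates with diketene, the Lacey–Dieckmann cyclisation of acetoacetyl derivatives onto esters and the biomimetic Claisen cyclisation of 3,5,7-triketo esters to acylphloroglucinols. No stereocentre is formed, and the spiro configuration set in step 8 cannot epimerise because C6 bears no hydrogen. The step needs C- over O-acylation of the enolate and Claisen rather than aldol ring closure: the lithium counter-ion in THF and the lactone-type acyl donor should favour C-acylation, and the only six-membered aldol mode would need the less acidic terminal methyl group to attack the hindered neopentyl ketone C5, whereas the Claisen mode is driven by formation of the triketone anion.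

**Step 10**
Reactants: 19 bis(triethylsilyl) ether of the unprenylated spiro trione; 20 prenyl bromide
Product: 22 bis(triethylsilyl) ether of the target, via monoprenyl trione 21 (not isolated)
Conditions: NaOMe, MeOH, 0 °C; prenyl bromide (2.5 equiv), 0 °C to rt
Reagents that add atoms: prenyl bromide (20), CC(C)=CCBr
Why: C-Alkylation of the dianion of the enolised β-triketone (vinylogous acid) in methanol, the reaction type used for gem-diprenylation of acylphloroglucinols, should take place twice at C4, the only ring A carbon that still bears hydrogen; no stereocentre remains at C4 and the tertiary silyl ethers are inert.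

**Step 11**
Reactants: 22 bis(triethylsilyl) ether of the target
Product: 23 target CNP0266834.1
Conditions: HF·pyridine, pyridine, THF, 0 °C to rt
Reagents that add atoms: none
Why: Fluoride-mediated cleavage of the two tertiary triethylsilyl ethers under buffered conditions should spare the enol, the prenyl groups and the tertiary alcohols; no stereocentre is affected.

**Compound list**
1 | (R)-(−)-linalool, (3R)-3,7-dimethylocta-1,6-dien-3-ol | C=C[C@](C)(O)CCC=C(C)C | starting material
2 | triethylsilyl trifluoromethanesulfonate | CC[Si](CC)(CC)OS(=O)(=O)C(F)(F)F | starting material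
3 | (3R)-3,7-dimethyl-3-[(triethylsilyl)oxy]octa-1,6-diene | C=C[C@](C)(O[Si](CC)(CC)CC)CCC=C(C)C | intermediate
4 | tert-butyl hydroperoxide | CC(C)(C)OO | starting material
5 | (2E,6R)-2,6-dimethyl-6-[(triethylsilyl)oxy]octa-2,7-dien-1-ol | C=C[C@](C)(O[Si](CC)(CC)CC)CC/C=C(\C)CO | intermediate
6 | (2E,6R)-2,6-dimethyl-6-[(triethylsilyl)oxy]octa-2,7-dienal | C=C[C@](C)(O[Si](CC)(CC)CC)CC/C=C(\C)C=O | intermediate
7 | trimethyl phosphonoacetate | COC(=O)CP(=O)(OC)OC | starting material
8 | methyl (2E,4E,8R)-4,8-dimethyl-8-[(triethylsilyl)oxy]deca-2,4,9-trienoate | C=C[C@](C)(O[Si](CC)(CC)CC)CC/C=C(\C)/C=C/C(=O)OC | intermediate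
9 | methyl (1R,3aR,6S,7aS)-1,4-dimethyl-1-[(triethylsilyl)oxy]-2,3,3a,6,7,7a-hexahydro-1H-indene-6-carboxylate (trans ring fusion, OSiEt3 cis to C7, ester on the face of H-7a) | COC(=O)[C@H]1C[C@H]2[C@@H](CC[C@@]2(C)O[Si](CC)(CC)CC)C(C)=C1 | intermediate
10 | dioxygen | O=O | starting material
11 | methyl (1R,3aR,4R,6S,7aS)-4-hydroxy-1,4-dimethyl-1-[(triethylsilyl)oxy]octahydro-1H-indene-6-carboxylate (4-OH equatorial, 4-CH3 axial and cis to the ester) | COC(=O)[C@H]1C[C@H]2[C@@H](CC[C@@]2(C)O[Si](CC)(CC)CC)[C@](C)(O)C1 | intermediate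
12 | methyl (1R,3aR,4R,6S,7aS)-1,4-dimethyl-1,4-bis[(triethylsilyl)oxy]octahydro-1H-indene-6-carboxylate | COC(=O)[C@H]1C[C@H]2[C@@H](CC[C@@]2(C)O[Si](CC)(CC)CC)[C@](C)(O[Si](CC)(CC)CC)C1 | intermediate
13 | acetyl chloride | CC(=O)Cl | starting material
14 | lithium ester enolate of 12 | [Li+].[O-]C(OC)=C1C[C@H]2[C@@H](CC[C@@]2(C)O[Si](CC)(CC)CC)[C@](C)(O[Si](CC)(CC)CC)C1 | intermediate
15 | methyl (1R,3aR,4R,6S,7aS)-6-acetyl-1,4-dimethyl-1,4-bis[(triethylsilyl)oxy]octahydro-1H-indene-6-carboxylate (ester axial and cis to the 4-methyl group, acetyl equatorial) | CC(=O)[C@@]1(C[C@H]2[C@@H](CC[C@@]2(C)O[Si](CC)(CC)CC)[C@](C)(O[Si](CC)(CC)CC)C1)C(=O)OC | intermediate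
16 | diketene, 4-methylideneoxetan-2-one | C=C1CC(=O)O1 | starting material
17 | lithium enolate of 15 at the acetyl methyl group | [Li+].[O-]C(=C)[C@@]1(C[C@H]2[C@@H](CC[C@@]2(C)O[Si](CC)(CC)CC)[C@](C)(O[Si](CC)(CC)CC)C1)C(=O)OC | intermediate
18 | methyl (1R,3aR,4R,6S,7aS)-6-(3,5-dioxohexanoyl)-1,4-dimethyl-1,4-bis[(triethylsilyl)oxy]octahydro-1H-indene-6-carboxylate (present as its lithium enolate) | CC(=O)CC(=O)CC(=O)[C@@]1(C[C@H]2[C@@H](CC[C@@]2(C)O[Si](CC)(CC)CC)[C@](C)(O[Si](CC)(CC)CC)C1)C(=O)OC | intermediate
19 | spiro trione: 2-acetyl-3-hydroxycyclohex-2-ene-1,5-dione whose C6 is C6' of (1'R,3a'R,4'R,7a'S)-1',4'-dimethyl-1',4'-bis[(triethylsilyl)oxy]octahydroindene, spiro carbon S (C1=O cis to the 4'-methyl group) | CC(=O)C1=C(O)CC(=O)[C@@]2(C[C@H]3[C@@H](CC[C@@]3(C)O[Si](CC)(CC)CC)[C@](C)(O[Si](CC)(CC)CC)C2)C1=O | intermediate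
20 | prenyl bromide, 1-bromo-3-methylbut-2-ene | CC(C)=CCBr | starting material
21 | 4-monoprenyl derivative of 19 (C4 configuration undefined, enolisable) | CC(=O)C1=C(O)C(CC=C(C)C)C(=O)[C@@]2(C[C@H]3[C@@H](CC[C@@]3(C)O[Si](CC)(CC)CC)[C@](C)(O[Si](CC)(CC)CC)C2)C1=O | intermediate
22 | 4,4-bis(3-methylbut-2-en-1-yl) derivative of 19, the bis(triethylsilyl) ether of the target | CC(=O)C1=C(O)C(CC=C(C)C)(CC=C(C)C)C(=O)[C@@]2(C[C@H]3[C@@H](CC[C@@]3(C)O[Si](CC)(CC)CC)[C@](C)(O[Si](CC)(CC)CC)C2)C1=O | intermediate
23 | CNP0266834.1: 2-acetyl-3-hydroxy-4,4-bis(3-methylbut-2-en-1-yl)cyclohex-2-ene-1,5-dione spiro-fused at C6 to C6' of (1'R,3a'R,4'R,7a'S)-1',4'-dihydroxy-1',4'-dimethyloctahydroindene, spiro carbon S | CC(=O)C1=C(O)C(CC=C(C)C)(CC=C(C)C)C(=O)[C@@]2(C[C@H]3[C@@H](CC[C@@]3(C)O)[C@](C)(O)C2)C1=O | target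

**Step count and risks**
Total step count: 11. Longest linear sequence: 11 steps (fully linear from 1).

Steps most likely to fail:

1. Step 9 (Proposed new method). The enolate may be O-acylated by diketene, proton transfer may quench it before C–C bond formation, or the Claisen closure onto the hindered axial ester may stall at the open triketo ester. Fallback with known chemistry, setting out from 15 and coming back at 23: soft enolisation of 15 (MgBr2·OEt2, i-Pr2NEt, CH2Cl2) and C-acylation with (E)-3-methoxybut-2-enoyl chloride should give β-diketone enol ether F1. Aqueous HCl in THF then hydrolyses the enol ether and removes both silyl groups to give triketo ester diol F2. NaOMe in MeOH under reflux closes ring A by Claisen (Dieckmann) condensation to trione diol F3. F3 is bis-prenylated under the conditions of step 10, the tertiary alcohols being inert, to give 23 directly.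

2. Step 5. The syn (endo-tether) transition state may compete and give the cis-fused bicycle, the methyl-inside rotamer may give the wrong configuration at C3a'/C7a' relative to C1', or the triene may oligomerise before it cyclises. Fallback setting out from 6 and coming back at 15, with the roles of the two ends reversed: Heck alkenylation of the vinyl group of 6 with methyl 2-bromoacrylate (Pd(OAc)2, P(o-tol)3, Ag2CO3, MeCN) should give trienal F4. A Me2AlCl-promoted intramolecular Diels–Alder reaction with the enal as activated dienophile (CH2Cl2, −78 to 0 °C, endo transition state) gives aldehyde F5, in which C4' is fixed stereospecifically by the (E)-geometry of the enal. Baeyer–Villiger oxidation (mCPBA, NaHCO3) with retention gives formate F6, K2CO3 in MeOH gives tertiary alcohol F7, and TESOTf with 2,6-lutidine gives bis-silyl enoate F8. Conjugate reduction of F8 with Li[HB(s-Bu)3] at −78 °C generates ester enolate 14, which is acetylated with AcCl as in step 8 to return to 15. This path also avoids step 6.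

3. Step 6. Oxygen capture by the C4' radical may show poor facial selectivity (axial C–O bond formation gives the C4' epimer), or the radical may simply be reduced. Fallback setting out from 9 and coming back at 11: OsO4 (cat.) with N-methylmorpholine N-oxide should dihydroxylate the alkene from the face opposite the pseudo-axial ester to give cis-diol F9. Selective acylation of the secondary hydroxyl with PhOC(S)Cl and pyridine gives thionocarbonate F10, and Barton–McCombie deoxygenation (Bu3SnH, AIBN, toluene, 80 °C) removes the C5' oxygen to return to 11.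

Further compounds
F1 | step 9 | methyl (1R,3aR,4R,6S,7aS)-6-[(4E)-5-methoxy-3-oxohex-4-enoyl]-1,4-dimethyl-1,4-bis[(triethylsilyl)oxy]octahydro-1H-indene-6-carboxylate | CO/C(C)=C/C(=O)CC(=O)[C@@]1(C[C@H]2[C@@H](CC[C@@]2(C)O[Si](CC)(CC)CC)[C@](C)(O[Si](CC)(CC)CC)C1)C(=O)OC
F2 | step 9 | methyl (1R,3aR,4R,6S,7aS)-6-(3,5-dioxohexanoyl)-1,4-dihydroxy-1,4-dimethyloctahydro-1H-indene-6-carboxylate | CC(=O)CC(=O)CC(=O)[C@@]1(C[C@H]2[C@@H](CC[C@@]2(C)O)[C@](C)(O)C1)C(=O)OC
F3 | step 9 | bis-desilylated 19 (unprenylated spiro trione diol) | CC(=O)C1=C(O)CC(=O)[C@@]2(C[C@H]3[C@@H](CC[C@@]3(C)O)[C@](C)(O)C2)C1=O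
F4 | step 5 | methyl (3E,5R,8E)-5,9-dimethyl-2-methylidene-10-oxo-5-[(triethylsilyl)oxy]deca-3,8-dienoate | C=C(C(=O)OC)/C=C/[C@](C)(O[Si](CC)(CC)CC)CC/C=C(\C)C=O
F5 | step 5 | methyl (1R,3aR,4R,7aS)-4-formyl-1,4-dimethyl-1-[(triethylsilyl)oxy]-2,3,3a,4,5,7a-hexahydro-1H-indene-6-carboxylate | COC(=O)C1=C[C@H]2[C@@H](CC[C@@]2(C)O[Si](CC)(CC)CC)[C@](C)(C=O)C1
F6 | step 5 | methyl (1R,3aR,4R,7aS)-4-(formyloxy)-1,4-dimethyl-1-[(triethylsilyl)oxy]-2,3,3a,4,5,7a-hexahydro-1H-indene-6-carboxylate | COC(=O)C1=C[C@H]2[C@@H](CC[C@@]2(C)O[Si](CC)(CC)CC)[C@](C)(OC=O)C1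
F7 | step 5 | methyl (1R,3aR,4R,7aS)-4-hydroxy-1,4-dimethyl-1-[(triethylsilyl)oxy]-2,3,3a,4,5,7a-hexahydro-1H-indene-6-carboxylate | COC(=O)C1=C[C@H]2[C@@H](CC[C@@]2(C)O[Si](CC)(CC)CC)[C@](C)(O)C1
F8 | step 5 | methyl (1R,3aR,4R,7aS)-1,4-dimethyl-1,4-bis[(triethylsilyl)oxy]-2,3,3a,4,5,7a-hexahydro-1H-indene-6-carboxylate | COC(=O)C1=C[C@H]2[C@@H](CC[C@@]2(C)O[Si](CC)(CC)CC)[C@](C)(O[Si](CC)(CC)CC)C1
F9 | step 6 | 5-hydroxy derivative of 11 (cis-4,5-diol, both hydroxyls on the face of H-3a) | COC(=O)[C@H]1C[C@H]2[C@@H](CC[C@@]2(C)O[Si](CC)(CC)CC)[C@](C)(O)[C@@H]1O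
F10 | step 6 | O-phenyl thionocarbonate of F9 at the secondary 5-hydroxyl | COC(=O)[C@H]1C[C@H]2[C@@H](CC[C@@]2(C)O[Si](CC)(CC)CC)[C@](C)(O)[C@@H]1OC(=S)Oc3ccccc3
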